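**Plan**
- Retrosynthetic cuts, in order: the C2–aryl bond of the upper chroman (ring B off, leaving a 2-methoxy acetal); then O1–C2 and C4–C4a of the upper pyran ring together, back to resorcinol and a propargylic alcohol on C6 of the lower flavan; then the alkyne–carbinol and C6–CHO bonds, back to 8-bromo-tetra-O-benzyl-(−)-epiafzelechin.
- Enabling feature: upper C4 is doubly benzylic, held between C4a (ortho to O1, para to the 7-OH of the resorcinol ring A) and C6 of the phloroglucinol-type ring A of the lower unit. The O1–C8a–C4a phenol unit can therefore add as a C,O-bisnucleophile across a C2–C3–C4 allenylidene whose C4 cation the lower ring stabilises.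
- Forward: protect the lower flavan-3-ol, block C8 with bromine, formylate C6, add ethyne; close the upper pyran ring by a ruthenium-allenylidene (3+3) annulation with resorcinol; add ring B at C2; hydrogenolyse.
- Stereochemistry: lower C2 and C3 come from (−)-epiafzelechin; upper C4 (R) from the chiral diruthenium catalyst; upper C2 (S) from aryl addition to the oxocarbenium ion anti to the C4 substituent (2,4-trans).
- Helpers removed later: the alkyne oxidation level at C2–C3 (enol ether, then acetal; steps 8 and 9), the C8 bromine and all benzyl ethers (step 10).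

Key step: step 6

Remark: (−)-epiafzelechin is taken as the purchasable chiral-pool material, and its benzyl ether is assumed to brominate at C8 before C6, as benzylated epicatechin does. In the names below, G = (2R,3R)-3,5,7-tris(benzyloxy)-2-[4-(benzyloxy)phenyl]-8-bromochroman-6-yl.

Step 1
Reactants: 1 (−)-epiafzelechin
Product: 2 (2R,3R)-5,7-bis(benzyloxy)-2-[4-(benzyloxy)phenyl]chroman-3-ol
Conditions: BnBr (3.3 equiv), K2CO3, DMF, 0 °C to rt, argon
Reagents that add atoms: benzyl bromide BrCc1ccccc1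
Why: Williamson etherification in which K2CO3 deprotonates only the three phenols, so the secondary 3-OH stays free and no stereocentre is touched.

Step 2
Reactants: 2 (2R,3R)-5,7-bis(benzyloxy)-2-[4-(benzyloxy)phenyl]chroman-3-ol
Product: 3 (2R,3R)-3,5,7-tris(benzyloxy)-2-[4-(benzyloxy)phenyl]chroman
Conditions: NaH, BnBr, DMF, 0 °C to rt
Reagents that add atoms: benzyl bromide BrCc1ccccc1
Why: Williamson etherification of the secondary alkoxide; with all phenols capped no quinone-methide ring opening is possible, so C2 and C3 keep their configuration.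

Step 3
Reactants: 3 (2R,3R)-3,5,7-tris(benzyloxy)-2-[4-(benzyloxy)phenyl]chroman
Product: 4 (2R,3R)-3,5,7-tris(benzyloxy)-2-[4-(benzyloxy)phenyl]-8-bromochroman
Conditions: NBS (1.0 equiv), CH2Cl2, −78 °C to rt
Reagents that add atoms: N-bromosuccinimide O=C1CCC(=O)N1Br
Why: Electrophilic aromatic bromination, which in 5,7-dialkoxyflavans should go to C8 of ring A in preference to the more hindered C6; the bromine then serves as a blocking group until step 10.

Step 4
Reactants: 4 (2R,3R)-3,5,7-tris(benzyloxy)-2-[4-(benzyloxy)phenyl]-8-bromochroman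
Product: 6 (2R,3R)-3,5,7-tris(benzyloxy)-2-[4-(benzyloxy)phenyl]-8-bromochroman-6-carbaldehyde (G–CHO), via iminium chloride 5 (not isolated)
Conditions: POCl3, DMF, 0 to 60 °C; then aq NaOAc, rt
Reagents that add atoms: N,N-dimethylformamide CN(C)C=O; water O
Why: Vilsmeier–Haack formylation: with C8 blocked the chloroiminium ion can only attack C6, which is still activated by three oxygen substituents (5-OBn and 7-OBn ortho, O1 para), and hydrolysis of the aryl iminium salt gives the aldehyde.

Step 5
Reactants: 6 G–CHO; 7 ethynylmagnesium bromide (HC≡CMgBr)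
Product: 8 1-G-prop-2-yn-1-ol (both carbinol epimers)
Conditions: THF, −40 to 0 °C; then pH 7 phosphate buffer
Reagents that add atoms: none
Why: Grignard addition of the acetylide to the aldehyde, with no exchange at the aryl bromide at this temperature; the carbinol centre forms as both epimers, which does not matter because it becomes planar in step 6.

Step 6
Reactants: 8 1-G-prop-2-yn-1-ol; 9 resorcinol
Product: 11 (4R)-4-G-4H-chromen-7-ol, via propargylated resorcinol 10 (not isolated)
Conditions: [(C5Me5)RuCl(μ-SR*)]2 (5 mol%, SR* = enantiopure SCH(Et)C6H2Ph3-2,3,5), NH4BF4 (10 mol%), 9 (4 equiv), ClCH2CH2Cl, 40 °C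
Reagents that add atoms: none
Why: The diruthenium complex converts the terminal propargylic alcohol, with loss of water, into a ruthenium allenylidene Ru=C=C=CH–G whose γ-carbon (the future C4) is a cation stabilised by the 2,4,6-trioxygenated ring A of the lower unit; C4 of resorcinol attacks this carbon (C4–C4a) to give 10, which, still bound to ruthenium as its vinylidene, is attacked at the α-carbon by the neighbouring phenolic oxygen (O1–C2) before protonolysis releases the 4H-chromene. The closest known reaction type is the ruthenium-allenylidene (3+3) annulation of 1-arylprop-2-yn-1-ols with electron-rich phenols and 2-naphthols, including its enantioselective form with chiral thiolate-bridged diruthenium catalysts. The pyran ring closes by intramolecular 6-endo-dig attack of oxygen on the vinylidene, that is, an anti-Markovnikov hydroalkoxylation of the alkyne. The only new stereocentre, C4, is set in the C–C bond-forming event by the chiral thiolate ligands, which shield one face of the planar γ-carbon; both carbinol epimers of 8 converge on the same allenylidene, the ligand antipode is fixed so that the 4R epimer results, and any 4S epimer is a diastereomer that should be separable. The step needs face selectivity (catalyst control must outrun uncatalysed ionisation of the electron-rich alcohol, hence the low temperature and little NH4BF4), site selectivity on resorcinol (C4 and C6 are equivalent, each ortho to one OH and para to the other, and only C-attack next to an OH can cyclise) and mono-annulation (secured by excess resorcinol).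

Step 7
Reactants: 11 (4R)-4-G-4H-chromen-7-ol
Product: 12 (4R)-7-(benzyloxy)-4-G-4H-chromene
Conditions: BnBr, K2CO3, DMF, rt
Reagents that add atoms: benzyl bromide BrCc1ccccc1
Why: Williamson etherification of the phenol; the enol ether and the C4 stereocentre are inert to K2CO3.

Step 8
Reactants: 12 (4R)-7-(benzyloxy)-4-G-4H-chromene
Product: 13 (4R)-7-(benzyloxy)-2-methoxy-4-G-chroman (both C2 anomers)
Conditions: MeOH, PPTS (cat.), CH2Cl2, rt
Reagents that add atoms: methanol CO
Why: Acid-catalysed Markovnikov addition of methanol to the cyclic enol ether (protonation at C3, capture at C2) gives the acetal as both anomers, whose C2 centre is erased again in step 9.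

Step 9
Reactants: 13 (4R)-7-(benzyloxy)-2-methoxy-4-G-chroman; 14 potassium [4-(benzyloxy)phenyl]trifluoroborate
Product: 15 (2S,4R)-7-(benzyloxy)-2-[4-(benzyloxy)phenyl]-4-G-chroman
Conditions: 14 (2 equiv), BF3·OEt2 (2 equiv), MeCN/CH2Cl2, −40 to 0 °C; then aq NaHCO3
Reagents that add atoms: none
Why: Oxocarbenium arylation with an organotrifluoroborate: BF3 turns 14 into the aryldifluoroborane and ionises the acetal to the chroman-2-yl oxocarbenium ion, and the aryl group is transferred through its ipso carbon on the face opposite to the bulky C4 aryl group (pseudo-axial to avoid the peri hydrogen at C5), which should set C2 as S (2,4-trans) from either anomer.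

Step 10
Reactants: 15 (2S,4R)-7-(benzyloxy)-2-[4-(benzyloxy)phenyl]-4-G-chroman
Product: 16 (2R,3R)-6-[(2S,4R)-7-hydroxy-2-(4-hydroxyphenyl)chroman-4-yl]-2-(4-hydroxyphenyl)chroman-3,5,7-triol (target)
Conditions: H2 (1 atm), Pd(OH)2/C, Et3N, THF/MeOH, rt
Reagents that add atoms: none
Why: Heterogeneous hydrogenolysis should cleave the six O-benzyl groups and the C8–Br bond (Et3N takes up HBr and keeps the medium non-acidic) while the cyclic benzylic ethers O1–C2 and all stereocentres survive, as in debenzylations of benzylated flavan-3-ol oligomers.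

**Compound list**
1 | (−)-epiafzelechin, (2R,3R)-2-(4-hydroxyphenyl)chroman-3,5,7-triol | c1c(O)cc2c(c1O)C[C@@H](O)[C@@H](c3ccc(O)cc3)O2 | starting material
2 | (2R,3R)-5,7-bis(benzyloxy)-2-[4-(benzyloxy)phenyl]chroman-3-ol | c1c(OCc3ccccc3)cc2c(c1OCc3ccccc3)C[C@@H](O)[C@@H](c3ccc(OCc4ccccc4)cc3)O2 | intermediate
3 | (2R,3R)-3,5,7-tris(benzyloxy)-2-[4-(benzyloxy)phenyl]chroman | c1c(OCc3ccccc3)cc2c(c1OCc3ccccc3)C[C@@H](OCc3ccccc3)[C@@H](c3ccc(OCc4ccccc4)cc3)O2 | intermediate
4 | (2R,3R)-3,5,7-tris(benzyloxy)-2-[4-(benzyloxy)phenyl]-8-bromochroman | c1c(OCc3ccccc3)c(Br)c2c(c1OCc3ccccc3)C[C@@H](OCc3ccccc3)[C@@H](c3ccc(OCc4ccccc4)cc3)O2 | intermediate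
5 | N-(G-methylidene)-N-methylmethanaminium chloride (aryl iminium chloride) | C[N+](C)=Cc1c(OCc3ccccc3)c(Br)c2c(c1OCc3ccccc3)C[C@@H](OCc3ccccc3)[C@@H](c3ccc(OCc4ccccc4)cc3)O2.[Cl-] | intermediate
6 | (2R,3R)-3,5,7-tris(benzyloxy)-2-[4-(benzyloxy)phenyl]-8-bromochroman-6-carbaldehyde (G–CHO) | O=Cc1c(OCc3ccccc3)c(Br)c2c(c1OCc3ccccc3)C[C@@H](OCc3ccccc3)[C@@H](c3ccc(OCc4ccccc4)cc3)O2 | intermediate
7 | ethynylmagnesium bromide | C#C[Mg]Br | starting material
8 | 1-G-prop-2-yn-1-ol (both carbinol epimers) | C#CC(O)c1c(OCc3ccccc3)c(Br)c2c(c1OCc3ccccc3)C[C@@H](OCc3ccccc3)[C@@H](c3ccc(OCc4ccccc4)cc3)O2 | intermediate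
9 | resorcinol (benzene-1,3-diol) | Oc1cccc(O)c1 | starting material
10 | 4-[(1R)-1-G-prop-2-yn-1-yl]benzene-1,3-diol | C#C[C@@H](c5c(OCc7ccccc7)c(Br)c6c(c5OCc7ccccc7)C[C@@H](OCc7ccccc7)[C@@H](c7ccc(OCc8ccccc8)cc7)O6)c1ccc(O)cc1O | intermediate
11 | (4R)-4-G-4H-chromen-7-ol | C1=C[C@@H](c5c(OCc7ccccc7)c(Br)c6c(c5OCc7ccccc7)C[C@@H](OCc7ccccc7)[C@@H](c7ccc(OCc8ccccc8)cc7)O6)c2ccc(O)cc2O1 | intermediate
12 | (4R)-7-(benzyloxy)-4-G-4H-chromene | C1=C[C@@H](c5c(OCc7ccccc7)c(Br)c6c(c5OCc7ccccc7)C[C@@H](OCc7ccccc7)[C@@H](c7ccc(OCc8ccccc8)cc7)O6)c2ccc(OCc3ccccc3)cc2O1 | intermediate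
13 | (4R)-7-(benzyloxy)-2-methoxy-4-G-chroman (both C2 anomers) | COC1C[C@@H](c5c(OCc7ccccc7)c(Br)c6c(c5OCc7ccccc7)C[C@@H](OCc7ccccc7)[C@@H](c7ccc(OCc8ccccc8)cc7)O6)c2ccc(OCc3ccccc3)cc2O1 | intermediate
14 | potassium [4-(benzyloxy)phenyl]trifluoroborate | [K+].F[B-](F)(F)c1ccc(OCc2ccccc2)cc1 | starting material
15 | (2S,4R)-7-(benzyloxy)-2-[4-(benzyloxy)phenyl]-4-G-chroman | c3ccccc3COc1ccc([C@@H]2C[C@@H](c5c(OCc7ccccc7)c(Br)c6c(c5OCc7ccccc7)C[C@@H](OCc7ccccc7)[C@@H](c7ccc(OCc8ccccc8)cc7)O6)c4ccc(OCc3ccccc3)cc4O2)cc1 | intermediate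
16 | (2R,3R)-6-[(2S,4R)-7-hydroxy-2-(4-hydroxyphenyl)chroman-4-yl]-2-(4-hydroxyphenyl)chroman-3,5,7-triol | Oc1ccc([C@@H]2C[C@@H](c3c(O)cc4c(c3O)C[C@@H](O)[C@@H](c3ccc(O)cc3)O4)c3ccc(O)cc3O2)cc1 | target

Total step count: 10. Longest linear sequence: 10 steps (from 1).

**Steps most likely to fail**

Step 6. The very electron-rich propargylic alcohol may ionise without the catalyst, which would erode face selectivity at C4 or lead to Meyer–Schuster rearrangement, and the donor-stabilised allenylidene may be captured only slowly by resorcinol. The fallback sets out from aldehyde 6 and comes back at acetal 13, with C4 fixed by diastereomer separation instead of catalyst control. Horner–Wadsworth–Emmons olefination of 6 with triethyl phosphonoacetate (NaH, THF) would give ethyl (E)-3-G-prop-2-enoate F1. Treatment of F1 and resorcinol 9 with CF3CO2H in CH2Cl2 (Friedel–Crafts hydroarylation at the benzylic carbon, then lactonisation) would give the 4-aryl-3,4-dihydrocoumarin as both C4 epimers; these are diastereomers, and chromatography would leave (4R)-4-G-7-hydroxychroman-2-one F2. Benzylation of the phenol (BnBr, K2CO3, acetone) would give (4R)-7-(benzyloxy)-4-G-chroman-2-one F3, reduction with i-Bu2AlH at −78 °C the lactol (4R)-7-(benzyloxy)-4-G-chroman-2-ol F4, and MeOH with PPTS the acetal 13.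

Step 9. Aryl transfer to the oxocarbenium ion may be slow, face selectivity at C2 may be incomplete, or the Lewis acid may ionise the product at C4 or C2. The fallback sets out from acetal 13 and comes back at 15, replacing the oxocarbenium addition by reagent-controlled reduction and ring closure with inversion. Hydrolysis of 13 (aq AcOH, THF) would give the lactol (4R)-7-(benzyloxy)-4-G-chroman-2-ol F4. Excess 4-(benzyloxy)phenylmagnesium bromide would add to its open hydroxy-aldehyde form to give the diol (3R)-3-[4-(benzyloxy)-2-hydroxyphenyl]-1-[4-(benzyloxy)phenyl]-3-G-propan-1-ol F5 (both carbinol epimers). Benzylic oxidation with MnO2 would give the ketone (3R)-3-[4-(benzyloxy)-2-hydroxyphenyl]-1-[4-(benzyloxy)phenyl]-3-G-propan-1-one F6. Corey–Bakshi–Shibata reduction with (S)-2-methyl-CBS-oxazaborolidine and BH3·SMe2 would give the (1R,3R)-carbinol F7, and Mitsunobu closure (PPh3, DIAD, THF) with inversion at the carbinol carbon would give 15.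

Step 4. Formylation at C6, flanked by two benzyloxy groups, may be sluggish, and the acidic medium may cleave benzyl ethers. The fallback sets out from bromide 4 and comes back at aldehyde 6, replacing electrophilic formylation by a halogen–metal exchange. Iodination at C6 (N-iodosuccinimide, cat. CF3CO2H, MeCN) would give (2R,3R)-3,5,7-tris(benzyloxy)-2-[4-(benzyloxy)phenyl]-8-bromo-6-iodochroman F8. Iodine–magnesium exchange with i-PrMgCl·LiCl (THF, −40 °C), selective over the bromide, followed by quenching with DMF would give 6.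

**Further compounds**
F1 | step 6 | ethyl (E)-3-G-prop-2-enoate | CCOC(=O)/C=C/c1c(OCc3ccccc3)c(Br)c2c(c1OCc3ccccc3)C[C@@H](OCc3ccccc3)[C@@H](c3ccc(OCc4ccccc4)cc3)O2
F2 | step 6 | (4R)-4-G-7-hydroxychroman-2-one | O=C1C[C@@H](c5c(OCc7ccccc7)c(Br)c6c(c5OCc7ccccc7)C[C@@H](OCc7ccccc7)[C@@H](c7ccc(OCc8ccccc8)cc7)O6)c2ccc(O)cc2O1
F3 | step 6 | (4R)-7-(benzyloxy)-4-G-chroman-2-one | O=C1C[C@@H](c5c(OCc7ccccc7)c(Br)c6c(c5OCc7ccccc7)C[C@@H](OCc7ccccc7)[C@@H](c7ccc(OCc8ccccc8)cc7)O6)c2ccc(OCc3ccccc3)cc2O1
F4 | step 6 | (4R)-7-(benzyloxy)-4-G-chroman-2-ol (both anomers) | OC1C[C@@H](c5c(OCc7ccccc7)c(Br)c6c(c5OCc7ccccc7)C[C@@H](OCc7ccccc7)[C@@H](c7ccc(OCc8ccccc8)cc7)O6)c2ccc(OCc3ccccc3)cc2O1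
F5 | step 9 | (3R)-3-[4-(benzyloxy)-2-hydroxyphenyl]-1-[4-(benzyloxy)phenyl]-3-G-propan-1-ol (both carbinol epimers) | c3ccccc3COc1ccc(C(O)C[C@@H](c5c(OCc7ccccc7)c(Br)c6c(c5OCc7ccccc7)C[C@@H](OCc7ccccc7)[C@@H](c7ccc(OCc8ccccc8)cc7)O6)c4ccc(OCc3ccccc3)cc4O)cc1
F6 | step 9 | (3R)-3-[4-(benzyloxy)-2-hydroxyphenyl]-1-[4-(benzyloxy)phenyl]-3-G-propan-1-one | c3ccccc3COc1ccc(C(=O)C[C@@H](c5c(OCc7ccccc7)c(Br)c6c(c5OCc7ccccc7)C[C@@H](OCc7ccccc7)[C@@H](c7ccc(OCc8ccccc8)cc7)O6)c4ccc(OCc3ccccc3)cc4O)cc1
F7 | step 9 | (1R,3R)-3-[4-(benzyloxy)-2-hydroxyphenyl]-1-[4-(benzyloxy)phenyl]-3-G-propan-1-ol | c3ccccc3COc1ccc([C@H](O)C[C@@H](c5c(OCc7ccccc7)c(Br)c6c(c5OCc7ccccc7)C[C@@H](OCc7ccccc7)[C@@H](c7ccc(OCc8ccccc8)cc7)O6)c4ccc(OCc3ccccc3)cc4O)cc1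
F8 | step 4 | (2R,3R)-3,5,7-tris(benzyloxy)-2-[4-(benzyloxy)phenyl]-8-bromo-6-iodochroman | Ic1c(OCc3ccccc3)c(Br)c2c(c1OCc3ccccc3)C[C@@H](OCc3ccccc3)[C@@H](c3ccc(OCc4ccccc4)cc3)O2
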